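**Plan**

1. Numbering: ring C1 (C=O), C2 (allyl), C3, C4 (quaternary C–OMe), C5 (C–OMe), C6; C7 is the side-chain CHMe. The target is 4R with a 2R side chain (C4 R, C7 R).
2. Retrosynthesis: cut C2=C3 of the six-membered dienone ring by aldol condensation. This works because C3 can be an aldehyde carbon on the non-enolisable quaternary C4, and C2 is the α′-carbon of the C5=C6–C1=O vinylogous ester. Then cut C5–OMe (methanol onto an ynone), C1–C6 (acetylide + pent-4-enal), C5≡C6 (homologation of an aldehyde) and C7–CH2Ar (benzyl Grignard on an epoxide).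
3. Forward: the chain is built acyclic. But-2-yn-1-ol → allylic alcohol 7 → epoxy alcohol 8 → diol 11 → alkyne 14 → ynone 18 → enol ether 19 → aldehyde 21; the only ring closes last (21 → 23).
4. Stereochemistry: Sharpless epoxidation with D-(−)-diethyl tartrate sets C4 and the epoxide carbon that becomes C7. Copper-catalysed SN2 opening by the benzyl Grignard inverts that carbon to C7 R. Neither centre is enolisable afterwards.

Key step: step 15

Remark: compounds 19–21 are drawn and named as the E enol ether (C4 and C1 cis), the isomer expected from step 12. Any Z isomer can be carried along, because methoxide interconverts the two by addition–elimination at C5.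

**Route**

Step 1
Reactants: 1 but-2-yn-1-ol
Product: 3 (2E)-2-iodobut-2-en-1-ol, via stannane 2 (not isolated)
Conditions: Bu3SnH, PdCl2(PPh3)2 (2 mol%), THF, 0 °C → rt; then I2, CH2Cl2, 0 °C
Reagents that add atoms: iodine, [I][I]
Why: Palladium-catalysed syn-hydrostannation of a propargylic alcohol places tin on C2 next to the carbinol carbon and iododestannylation goes with retention, so H and I are cis (E); the minor 3-stannyl regioisomer is removed by chromatography at the iodide stage.

Step 2
Reactants: 3 (2E)-2-iodobut-2-en-1-ol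
Product: 4 {[(2E)-2-iodobut-2-en-1-yl]oxy}tri(propan-2-yl)silane
Conditions: TIPSCl, imidazole, DMF, rt
Reagents that add atoms: chlorotri(propan-2-yl)silane, CC(C)[Si](Cl)(C(C)C)C(C)C
Why: Standard silylation of a primary alcohol; the bulky TIPS ether should withstand organometallics and base and resist 1,2-silyl migration until fluoride removal in step 13.

Step 3
Reactants: 4 TIPS-protected vinyl iodide
Product: 7 (2Z)-2-({[tri(propan-2-yl)silyl]oxy}methyl)but-2-en-1-ol, via vinyllithium 5 (not isolated), via enal 6 (not isolated)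
Conditions: t-BuLi (2.1 equiv), Et2O, −78 °C; DMF, −78 → 0 °C; then MeOH, NaBH4, 0 °C
Reagents that add atoms: N,N-dimethylformamide, CN(C)C=O
Why: Iodine–lithium exchange retains alkene geometry, DMF formylates the vinyllithium (Bouveault formylation) and borohydride reduces the enal 1,2 in the same flask, so the new CH2OH ends trans to the methyl group.

Step 4
Reactants: 7 allylic alcohol
Product: 8 [(2S,3R)-3-methyl-2-({[tri(propan-2-yl)silyl]oxy}methyl)oxiran-2-yl]methanol
Conditions: Ti(OiPr)4 (10 mol%), D-(−)-diethyl tartrate (12 mol%), t-BuOOH, 4 Å MS, CH2Cl2, −20 °C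
Reagents that add atoms: tert-butyl hydroperoxide, CC(C)(C)OO
Why: Katsuki–Sharpless asymmetric epoxidation of a 2-substituted allylic alcohol whose 3-substituent is trans to the carbinol, a well-behaved substrate class; the D-(−)-tartrate ligand selects the face that gives the 2S,3R epoxide and so fixes the future C4.

Step 5
Reactants: 9 4-(chloromethyl)-1,2-dimethoxybenzene (3,4-dimethoxybenzyl chloride)
Product: 10 (3,4-dimethoxybenzyl)magnesium chloride
Conditions: Mg turnings, THF, 0 °C, slow addition; solution used directly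
Reagents that add atoms: magnesium, [Mg]
Why: Grignard formation from a benzylic chloride; low temperature and dilution hold back Wurtz coupling.

Step 6
Reactants: 8 epoxy alcohol; 10 (3,4-dimethoxybenzyl)magnesium chloride
Product: 11 (2S,3R)-4-(3,4-dimethoxyphenyl)-3-methyl-2-({[tri(propan-2-yl)silyl]oxy}methyl)butane-1,2-diol
Conditions: 10 (4 equiv), CuBr·SMe2 (20 mol%), THF, −30 → 0 °C; aq. NH4Cl
Reagents that add atoms: none
Why: Copper-catalysed Grignard opening of a 2,3-epoxy alcohol; C2 is quaternary, so SN2 attack should occur at C3 with inversion, which sets C7 (R) beside the tertiary carbinol C4 fixed in step 4.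

Step 7
Reactants: 11 diol
Product: 12 (2R,3R)-4-(3,4-dimethoxyphenyl)-2-hydroxy-3-methyl-2-({[tri(propan-2-yl)silyl]oxy}methyl)butanal
Conditions: SO3·pyridine, DMSO, i-Pr2NEt, CH2Cl2, 0 °C; used crude
Reagents that add atoms: none
Why: Parikh–Doering oxidation takes the primary alcohol to the aldehyde, leaves the tertiary alcohol alone and cannot cleave the 1,2-diol.

Step 8
Reactants: 12 α-hydroxy aldehyde
Product: 13 (3S,4R)-5-(3,4-dimethoxyphenyl)-4-methyl-3-({[tri(propan-2-yl)silyl]oxy}methyl)pent-1-yn-3-ol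
Conditions: dimethyl (1-diazo-2-oxopropyl)phosphonate, K2CO3, MeOH, 0 °C → rt
Reagents that add atoms: dimethyl (1-diazo-2-oxopropyl)phosphonate, CC(=O)C(=[N+]=[N-])P(=O)(OC)OC
Why: Ohira–Bestmann variant of the Seyferth–Gilbert homologation converts the non-enolisable aldehyde into the terminal alkyne under mild carbonate conditions without touching C4.

Step 9
Reactants: 13 tertiary propargylic alcohol
Product: 14 {[(2S,3R)-4-(3,4-dimethoxyphenyl)-2-ethynyl-2-methoxy-3-methylbutyl]oxy}tri(propan-2-yl)silane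
Conditions: NaH, MeI, THF–DMF, 0 °C
Reagents that add atoms: iodomethane, CI
Why: Williamson methylation of the tertiary alkoxide; NaH at 0 °C should not deprotonate the acetylenic C–H, and the TIPS group is too hindered to migrate to the tertiary oxygen.

Step 10
Reactants: 14 terminal alkyne; 15 pent-4-enal
Product: 17 (5RS,8S,9R)-10-(3,4-dimethoxyphenyl)-8-methoxy-9-methyl-8-({[tri(propan-2-yl)silyl]oxy}methyl)dec-1-en-6-yn-5-ol, via lithium acetylide 16 (not isolated)
Conditions: n-BuLi, THF, −78 °C; then 15, −78 °C; H2O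
Reagents that add atoms: none
Why: Deprotonation of the terminal alkyne and 1,2-addition of the lithium acetylide to the aldehyde; the new carbinol centre forms as a mixture that is erased in step 11.

Step 11
Reactants: 17 propargylic alcohol
Product: 18 (8S,9R)-10-(3,4-dimethoxyphenyl)-8-methoxy-9-methyl-8-({[tri(propan-2-yl)silyl]oxy}methyl)dec-1-en-6-yn-5-one
Conditions: Dess–Martin periodinane, pyridine, CH2Cl2, 0 °C → rt
Reagents that add atoms: none
Why: Dess–Martin oxidation of a secondary propargylic alcohol gives the ynone under near-neutral conditions that spare the alkene, the silyl ether and the electron-rich arene.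

Step 12
Reactants: 18 ynone
Product: 19 (6E,8R,9R)-10-(3,4-dimethoxyphenyl)-7,8-dimethoxy-9-methyl-8-({[tri(propan-2-yl)silyl]oxy}methyl)deca-1,6-dien-5-one
Conditions: NaOMe (0.2 equiv), MeOH, 0 °C
Reagents that add atoms: methanol, CO
Why: Base-catalysed oxa-Michael addition of methanol to the ynone; the allenolate should be protonated at C6 from the side of the small methoxy group, away from quaternary C4, so C4 and the acyl carbon C1 end cis (E).

Step 13
Reactants: 19 silyl ether
Product: 20 (6E,8R,9R)-10-(3,4-dimethoxyphenyl)-8-(hydroxymethyl)-7,8-dimethoxy-9-methyldeca-1,6-dien-5-one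
Conditions: TBAF, AcOH (1:1), THF, 0 °C → rt
Reagents that add atoms: none
Why: Fluoride cleavage of the primary TIPS ether; acetic acid buffering avoids a free alkoxide and with it retro-aldol loss of formaldehyde.

Step 14
Reactants: 20 primary alcohol
Product: 21 (2S,3E)-2-[(2R)-1-(3,4-dimethoxyphenyl)propan-2-yl]-2,3-dimethoxy-5-oxonona-3,8-dienal
Conditions: Dess–Martin periodinane, pyridine, CH2Cl2, 0 °C → rt; used without chromatography
Reagents that add atoms: none
Why: Dess–Martin oxidation of the neopentyl-type primary alcohol gives the aldehyde, which has no α-hydrogen and so cannot epimerise C4.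

Step 15
Reactants: 21 keto aldehyde
Product: 23 (4R)-4-[(2R)-1-(3,4-dimethoxyphenyl)propan-2-yl]-4,5-dimethoxy-2-(prop-2-en-1-yl)cyclohexa-2,5-dien-1-one, via aldol 22 (not isolated)
Conditions: NaOMe (0.5 equiv), MeOH, 0 °C → rt
Reagents that add atoms: none
Why: Methoxide reversibly forms the cross-conjugated α′-enolate at C2, the only enolisable site because C4 is quaternary and the aldehyde has no α-hydrogen; the enolate adds to the C3 aldehyde and aldol 22 loses water by E1cB to form C2=C3. The closest known reaction type is the base-mediated intramolecular aldol condensation of a keto aldehyde through the α′-enolate of a vinylogous ester (the enolate used in Stork–Danheiser chemistry). The six-membered ring closes in a 6-(enolendo)-exo-trig mode. No stereocentre is created, since C2 and C3 become sp2 and C4 and C7 are untouched. The step needs the E enol ether and chemoselectivity against loss of the formyl group: methoxide interconverts E and Z by degenerate addition–elimination at C5, and closure at 0 °C should outpace C3–C4 cleavage, whose leaving carbanion is only a weakly stabilised α-alkoxy dienolate. Dehydration is irreversible and the dienone cannot aromatise because C4 is quaternary.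

**Compound list**

1 | but-2-yn-1-ol | CC#CCO | starting material
2 | (2E)-2-(tributylstannyl)but-2-en-1-ol | C/C=C(CO)/[Sn](CCCC)(CCCC)CCCC | intermediate
3 | (2E)-2-iodobut-2-en-1-ol | C/C=C(CO)/I | intermediate
4 | {[(2E)-2-iodobut-2-en-1-yl]oxy}tri(propan-2-yl)silane | C/C=C(CO[Si](C(C)C)(C(C)C)C(C)C)/I | intermediate
5 | [(2Z)-1-{[tri(propan-2-yl)silyl]oxy}but-2-en-2-yl]lithium | C/C=C(CO[Si](C(C)C)(C(C)C)C(C)C)/[Li] | intermediate
6 | (2E)-2-({[tri(propan-2-yl)silyl]oxy}methyl)but-2-enal | C/C=C(CO[Si](C(C)C)(C(C)C)C(C)C)/C=O | intermediate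
7 | (2Z)-2-({[tri(propan-2-yl)silyl]oxy}methyl)but-2-en-1-ol | C/C=C(CO[Si](C(C)C)(C(C)C)C(C)C)/CO | intermediate
8 | [(2S,3R)-3-methyl-2-({[tri(propan-2-yl)silyl]oxy}methyl)oxiran-2-yl]methanol | C[C@H]1O[C@@]1(CO)CO[Si](C(C)C)(C(C)C)C(C)C | intermediate
9 | 4-(chloromethyl)-1,2-dimethoxybenzene | COc1ccc(CCl)cc1OC | starting material
10 | (3,4-dimethoxybenzyl)magnesium chloride | COc1ccc(C[Mg]Cl)cc1OC | intermediate
11 | (2S,3R)-4-(3,4-dimethoxyphenyl)-3-methyl-2-({[tri(propan-2-yl)silyl]oxy}methyl)butane-1,2-diol | CC(C)[Si](C(C)C)(C(C)C)OC[C@](O)([C@H](C)Cc1ccc(OC)c(OC)c1)CO | intermediate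
12 | (2R,3R)-4-(3,4-dimethoxyphenyl)-2-hydroxy-3-methyl-2-({[tri(propan-2-yl)silyl]oxy}methyl)butanal | CC(C)[Si](C(C)C)(C(C)C)OC[C@](O)([C@H](C)Cc1ccc(OC)c(OC)c1)C=O | intermediate
13 | (3S,4R)-5-(3,4-dimethoxyphenyl)-4-methyl-3-({[tri(propan-2-yl)silyl]oxy}methyl)pent-1-yn-3-ol | CC(C)[Si](C(C)C)(C(C)C)OC[C@](O)([C@H](C)Cc1ccc(OC)c(OC)c1)C#C | intermediate
14 | {[(2S,3R)-4-(3,4-dimethoxyphenyl)-2-ethynyl-2-methoxy-3-methylbutyl]oxy}tri(propan-2-yl)silane | CC(C)[Si](C(C)C)(C(C)C)OC[C@](OC)([C@H](C)Cc1ccc(OC)c(OC)c1)C#C | intermediate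
15 | pent-4-enal | C=CCCC=O | starting material
16 | lithium acetylide of 14 | CC(C)[Si](C(C)C)(C(C)C)OC[C@](OC)([C@H](C)Cc1ccc(OC)c(OC)c1)C#C[Li] | intermediate
17 | (5RS,8S,9R)-10-(3,4-dimethoxyphenyl)-8-methoxy-9-methyl-8-({[tri(propan-2-yl)silyl]oxy}methyl)dec-1-en-6-yn-5-ol | CC(C)[Si](C(C)C)(C(C)C)OC[C@](OC)([C@H](C)Cc1ccc(OC)c(OC)c1)C#CC(O)CCC=C | intermediate
18 | (8S,9R)-10-(3,4-dimethoxyphenyl)-8-methoxy-9-methyl-8-({[tri(propan-2-yl)silyl]oxy}methyl)dec-1-en-6-yn-5-one | CC(C)[Si](C(C)C)(C(C)C)OC[C@](OC)([C@H](C)Cc1ccc(OC)c(OC)c1)C#CC(=O)CCC=C | intermediate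
19 | (6E,8R,9R)-10-(3,4-dimethoxyphenyl)-7,8-dimethoxy-9-methyl-8-({[tri(propan-2-yl)silyl]oxy}methyl)deca-1,6-dien-5-one | CC(C)[Si](C(C)C)(C(C)C)OC[C@](OC)([C@H](C)Cc1ccc(OC)c(OC)c1)/C(OC)=C\C(=O)CCC=C | intermediate
20 | (6E,8R,9R)-10-(3,4-dimethoxyphenyl)-8-(hydroxymethyl)-7,8-dimethoxy-9-methyldeca-1,6-dien-5-one | OC[C@](OC)([C@H](C)Cc1ccc(OC)c(OC)c1)/C(OC)=C\C(=O)CCC=C | intermediate
21 | (2S,3E)-2-[(2R)-1-(3,4-dimethoxyphenyl)propan-2-yl]-2,3-dimethoxy-5-oxonona-3,8-dienal | O=C[C@](OC)([C@H](C)Cc1ccc(OC)c(OC)c1)/C(OC)=C\C(=O)CCC=C | intermediate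
22 | (4R)-4-[(2R)-1-(3,4-dimethoxyphenyl)propan-2-yl]-5-hydroxy-3,4-dimethoxy-6-(prop-2-en-1-yl)cyclohex-2-en-1-one (C5/C6 mixture) | C=CCC1C(O)[C@](OC)([C@H](C)Cc2ccc(OC)c(OC)c2)C(OC)=CC1=O | intermediate
23 | (4R)-4-[(2R)-1-(3,4-dimethoxyphenyl)propan-2-yl]-4,5-dimethoxy-2-(prop-2-en-1-yl)cyclohexa-2,5-dien-1-one | C=CCC1=C[C@](OC)([C@H](C)Cc2ccc(OC)c(OC)c2)C(OC)=CC1=O | target

**Count**

Total steps: 15. Longest linear sequence: 14 steps (steps 1–4 and 6–15, from but-2-yn-1-ol); step 5 is a one-step side branch.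

**Steps most likely to fail**

1. Step 15. Methoxide attack at the aldehyde may lead to loss of the formyl group (retro-Claisen-type cleavage of C3–C4), or equilibration of the enol ether may lag behind the side reactions. Fallback: set out from the E isomer of 21 and form the α′-enolate irreversibly with LiHMDS (THF, −78 °C), which has no nucleophilic oxygen; a proton quench gives aldol 22. Mesylation (MsCl, Et3N, CH2Cl2, 0 °C) gives the mesylate F1, and DBU (CH2Cl2, rt) eliminates it to rejoin the route at 23.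

2. Step 6. SN2 attack at C3 beside the quaternary carbon may be slow, so that magnesium-halide-induced epoxide rearrangement and Wurtz coupling of the benzylic Grignard take over. Fallback: set out from 8 and open it with the smaller, more reactive vinyl nucleophile (vinylmagnesium bromide, CuBr·SMe2, THF) to give the vinyl diol F2. Ozonolysis (O3, CH2Cl2–MeOH, −78 °C; Me2S) gives the lactol F3. 3,4-Dimethoxyphenylmagnesium bromide (THF, 0 °C) adds to its open form to give the benzylic triol F4. Hydrogenolysis of the electron-rich benzylic alcohol (H2, Pd/C, EtOH, trace AcOH; no alkene is present at this stage) rejoins the route at 11.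

3. Step 12. Attack at the hindered alkyne carbon may be slow, or protonation of the allenolate may occur on the wrong face and give the Z enol ether, which cannot cyclise. Fallback: set out from 18 and remove the silyl group first (TBAF, AcOH, THF) to give the hydroxy ynone F5. Methanol addition under equilibrating conditions (NaOMe, MeOH, rt) then follows; only the E adduct can close onto the C1 ketone as the six-membered hemiketal F6, which should pull the E/Z equilibrium to the E series. F6 is in equilibrium with the open hydroxy enone, so the route is rejoined at 20.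

**Further compounds**

F1 | step 15 | (1RS,2R,6RS)-2-[(2R)-1-(3,4-dimethoxyphenyl)propan-2-yl]-2,3-dimethoxy-5-oxo-6-(prop-2-en-1-yl)cyclohex-3-en-1-yl methanesulfonate | C=CCC1C(OS(C)(=O)=O)[C@](OC)([C@H](C)Cc2ccc(OC)c(OC)c2)C(OC)=CC1=O
F2 | step 6 | (2S,3R)-3-methyl-2-({[tri(propan-2-yl)silyl]oxy}methyl)pent-4-ene-1,2-diol | CC(C)[Si](C(C)C)(C(C)C)OC[C@](O)([C@H](C)C=C)CO
F3 | step 6 | (3S,4S)-3-methyl-4-({[tri(propan-2-yl)silyl]oxy}methyl)oxolane-2,4-diol (anomer mixture) | CC(C)[Si](C(C)C)(C(C)C)OC[C@]1(O)[C@H](C)C(O)OC1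
F4 | step 6 | (2S,3R,4RS)-4-(3,4-dimethoxyphenyl)-3-methyl-2-({[tri(propan-2-yl)silyl]oxy}methyl)butane-1,2,4-triol | CC(C)[Si](C(C)C)(C(C)C)OC[C@](O)([C@H](C)C(O)c1ccc(OC)c(OC)c1)CO
F5 | step 12 | (8S,9R)-10-(3,4-dimethoxyphenyl)-8-(hydroxymethyl)-8-methoxy-9-methyldec-1-en-6-yn-5-one | OC[C@](OC)([C@H](C)Cc1ccc(OC)c(OC)c1)C#CC(=O)CCC=C
F6 | step 12 | (2RS,5R)-2-(but-3-en-1-yl)-5-[(2R)-1-(3,4-dimethoxyphenyl)propan-2-yl]-4,5-dimethoxy-5,6-dihydro-2H-pyran-2-ol | C=CCCC1(O)C=C(OC)[C@@](OC)([C@H](C)Cc2ccc(OC)c(OC)c2)CO1
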